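The plan rests on deleting the lactone oxygen O10 from the dioxepinone: C11 is then bonded directly to ring-B carbon C9a and the core is a xanthone whose ring B (the later chromanone arene) comes from 3,4,5-trimethoxytoluene, with two equivalent free positions. The key step restores O10 by a Baeyer–Villiger-type oxidation: C9a, para to a methoxy group, migrates from the carbonyl carbon to oxygen, which makes the C11–O10 and O10–C9a bonds, expands the pyranone to the dioxepinone and sets the fourth ring-B oxygen in one operation. Its precursor is a 1,8-dimethylxanthone with two methoxy groups on ring B and, on ring A, an acetoxy group para to the carbonyl.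

Key step: step 5

Remark: ring A is the orsellinate-derived ring bearing the lactone carbonyl and ring B the trimethoxytoluene-derived ring; dioxepinone atoms are numbered as in 11H-dibenzo[b,e][1,4]dioxepin-11-one (C11 carbonyl, O10 ester oxygen on C9a, O5 ether oxygen); compounds 1, 3 and 11 are taken to be purchasable; the target has no stereocentre and none is created in any step.

Step 1
Reactants: 1 orsellinic acid (2,4-dihydroxy-6-methylbenzoic acid)
Product: 2 2,4-diacetoxy-6-methylbenzoic acid
Conditions: Ac2O, pyridine, 0 °C → rt; aq. HCl work-up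
Reagents that add atoms: acetic anhydride, CC(=O)OC(C)=O
Why: Pyridine-promoted O-acetylation of both phenols; any mixed anhydride formed at the carboxyl group is hydrolysed at work-up, and the two acetates switch off ring A as a nucleophile for step 2.

Step 2
Reactants: 2 2,4-diacetoxy-6-methylbenzoic acid; 3 3,4,5-trimethoxytoluene
Product: 5 (2,4-diacetoxy-6-methylphenyl)(2,3,4-trimethoxy-6-methylphenyl)methanone, via acid chloride 4 (not isolated)
Conditions: (COCl)2, cat. DMF, CH2Cl2, rt; evaporate; then 3, SnCl4, CH2Cl2, 0 °C → rt
Reagents that add atoms: none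
Why: Friedel–Crafts acylation through the acylium ion of the di-ortho-substituted aroyl chloride 4: the two free positions of 3 are equivalent, each ortho to one methoxy group and para to another, and SnCl4 is mild enough to leave the methoxy group next to the new ketone, the later leaving group, in place.

Step 3
Reactants: 5 (2,4-diacetoxy-6-methylphenyl)(2,3,4-trimethoxy-6-methylphenyl)methanone
Product: 7 6-hydroxy-3,4-dimethoxy-1,8-dimethyl-9H-xanthen-9-one, via dihydroxybenzophenone 6 (not isolated)
Conditions: Me4NOH (aq), pyridine, reflux; then aq. HCl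
Reagents that add atoms: none
Why: Hydroxide cleaves both acetates and the ring-A 2-phenoxide of 6 then closes the pyranone by intramolecular nucleophilic aromatic substitution (addition–elimination) at the ring-B carbon whose methoxy group is ortho to the ketone, the standard base-induced conversion of 2-hydroxy-2'-methoxybenzophenones into xanthones; only this one phenoxide and this one methoxy group can reach each other.

Step 4
Reactants: 7 6-hydroxy-3,4-dimethoxy-1,8-dimethyl-9H-xanthen-9-one
Product: 8 5,6-dimethoxy-1,8-dimethyl-9-oxo-9H-xanthen-3-yl acetate (the O-acetate of 7)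
Conditions: Ac2O, pyridine, cat. DMAP, rt
Reagents that add atoms: acetic anhydride, CC(=O)OC(C)=O
Why: DMAP-catalysed acyl transfer to the phenol; as its acetate the ring-A oxygen para to the carbonyl is only a weak donor during the oxidation and can later be removed by acid methanolysis without base.

Step 5
Reactants: 8 5,6-dimethoxy-1,8-dimethyl-9-oxo-9H-xanthen-3-yl acetate
Product: 10 6,7-dimethoxy-1,9-dimethyl-11-oxo-11H-dibenzo[b,e][1,4]dioxepin-3-yl acetate, via Criegee adduct 9 (not isolated)
Conditions: CF3CO3H [from (CF3CO)2O and urea·H2O2], CF3CO2H–CH2Cl2, 0 °C → rt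
Reagents that add atoms: trifluoroperacetic acid, OOC(=O)C(F)(F)F
Why: Proposed new method: the peracid should add to the acid-activated C9 carbonyl of 8, helped by relief of the crowding between the carbonyl oxygen and the 1- and 8-methyl groups, to give the peroxy adduct 9, from which the ring-B carbon shifts to the nearer peroxide oxygen as trifluoroacetate leaves. The closest known reactions are Baeyer–Villiger oxidations of benzophenones to aryl benzoates and of fluorenones to benzocoumarins, whereas a xanthone carbonyl, a doubly vinylogous ester, has not been shown to react in this way. The one new ring, the seven-membered dioxepinone, is closed by ring expansion: the 1,2-aryl shift inserts the oxygen into the existing six-membered pyranone, so no open-chain cyclisation is involved. No stereocentre is formed. The step needs ring B and not ring A to migrate; both candidate carbons carry the same ortho groups (a methyl group and the ring oxygen), so the para substituent decides, methoxy on ring B against the weakly donating acetoxy on ring A. It also needs attack at the carbonyl and not on the arenes; in trifluoroacetic acid the carbonyl-protonated xanthone is deactivated towards electrophilic hydroxylation, and the peracid is held near one equivalent because product 10 is the more oxidisable species.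

Step 6
Reactants: 10 6,7-dimethoxy-1,9-dimethyl-11-oxo-11H-dibenzo[b,e][1,4]dioxepin-3-yl acetate; 11 3-methylbut-2-enoyl chloride
Product: 14 6-methoxy pyranone-fused depsidone acetate (2,2-dimethyl-2,3-dihydro-4H-pyran-4-one ring fused at C7–C8 of 10; ring oxygen on C7; ketone carbon on C8; 3-OAc; 6-OMe), via methoxyaryl enone 12 (not isolated), via hydroxyaryl enone 13 (not isolated)
Conditions: AlCl3, CH2Cl2, 0 °C → rt; aq. HCl
Reagents that add atoms: none
Why: Friedel–Crafts acylation at C8 (the only free ring-B position, ortho to the 7-methoxy group and para to the O5 ether oxygen), chelation-driven cleavage by AlCl3 of the methoxy group ortho to the new ketone, and 6-endo oxa-Michael closure of the freed 7-hydroxyl onto the enone, the classical one-flask route from methoxyarenes to 2,2-dimethylchroman-4-ones; ring A is held back by its acetate and the lactone carbonyl.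

Step 7
Reactants: 14 6-methoxy pyranone-fused depsidone acetate
Product: 16 3,6-dihydroxy pyranone-fused depsidone (14 with 3-OH and 6-OH free), via hydroxychromanone acetate 15 (not isolated)
Conditions: BBr3, CH2Cl2, −78 → 0 °C; then MeOH, rt
Reagents that add atoms: none
Why: Lewis-acid cleavage of the remaining aryl methyl ether (bromide attacks the methyl group of the boron-complexed ether), then methanolysis of the unhindered aryl acetate catalysed by the HBr released on the methanol quench; the lactone carbonyl, flanked by the 1-methyl group and the ring oxygen, should not exchange, and no base touches the dioxepinone.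

Step 8
Reactants: 16 3,6-dihydroxy pyranone-fused depsidone
Product: 17 target CNP0271978.0 (16 with a formyl group at C4)
Conditions: Cl2CHOMe, TiCl4, CH2Cl2, −10 °C → rt; then aq. HCl
Reagents that add atoms: dichloromethyl methyl ether, COC(Cl)Cl; water, O
Why: Rieche formylation ortho to the titanium-bound ring-A phenoxide: ring B has no free position, and of the two ortho sites C4 lies between the phenol and ether oxygens (the site attacked in orsellinate esters and other 2-oxy-4-hydroxyaryl carbonyl compounds), while C2 is crowded by the 1-methyl group buttressed against the lactone carbonyl.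

Compound list
1 | orsellinic acid (2,4-dihydroxy-6-methylbenzoic acid) | Cc1cc(O)cc(O)c1C(O)=O | starting material
2 | 2,4-diacetoxy-6-methylbenzoic acid | Cc1cc(OC(C)=O)cc(OC(C)=O)c1C(O)=O | intermediate
3 | 3,4,5-trimethoxytoluene | COc1cc(C)cc(OC)c1OC | starting material
4 | 2,4-diacetoxy-6-methylbenzoyl chloride (not isolated) | Cc1cc(OC(C)=O)cc(OC(C)=O)c1C(Cl)=O | intermediate
5 | (2,4-diacetoxy-6-methylphenyl)(2,3,4-trimethoxy-6-methylphenyl)methanone | Cc1cc(OC(C)=O)cc(OC(C)=O)c1C(=O)c1c(C)cc(OC)c(OC)c1OC | intermediate
6 | (2,4-dihydroxy-6-methylphenyl)(2,3,4-trimethoxy-6-methylphenyl)methanone (not isolated) | Cc1cc(O)cc(O)c1C(=O)c1c(C)cc(OC)c(OC)c1OC | intermediate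
7 | 6-hydroxy-3,4-dimethoxy-1,8-dimethyl-9H-xanthen-9-one | Cc1cc(O)cc2oc3c(OC)c(OC)cc(C)c3c(=O)c12 | intermediate
8 | 5,6-dimethoxy-1,8-dimethyl-9-oxo-9H-xanthen-3-yl acetate (key-step precursor; acetoxy on ring A para to the carbonyl, both methoxy groups on ring B) | Cc1cc(OC(C)=O)cc2oc3c(OC)c(OC)cc(C)c3c(=O)c12 | intermediate
9 | 9-hydroxy-5,6-dimethoxy-1,8-dimethyl-9-(trifluoroacetylperoxy)-9H-xanthen-3-yl acetate (Criegee adduct, not isolated) | Cc1cc(OC(C)=O)cc2Oc3c(OC)c(OC)cc(C)c3C(O)(OOC(=O)C(F)(F)F)c12 | intermediate
10 | 6,7-dimethoxy-1,9-dimethyl-11-oxo-11H-dibenzo[b,e][1,4]dioxepin-3-yl acetate (key-step product) | Cc1cc(OC(C)=O)cc2c1C(=O)Oc1c(C)cc(OC)c(OC)c1O2 | intermediate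
11 | 3-methylbut-2-enoyl chloride | CC(C)=CC(Cl)=O | starting material
12 | 6,7-dimethoxy-1,9-dimethyl-8-(3-methylbut-2-enoyl)-11-oxo-11H-dibenzo[b,e][1,4]dioxepin-3-yl acetate (not isolated) | Cc1cc(OC(C)=O)cc2c1C(=O)Oc1c(C)c(C(=O)C=C(C)C)c(OC)c(OC)c1O2 | intermediate
13 | 7-hydroxy-6-methoxy-1,9-dimethyl-8-(3-methylbut-2-enoyl)-11-oxo-11H-dibenzo[b,e][1,4]dioxepin-3-yl acetate (not isolated) | Cc1cc(OC(C)=O)cc2c1C(=O)Oc1c(C)c(C(=O)C=C(C)C)c(O)c(OC)c1O2 | intermediate
14 | depsidone 10 carrying a 2,2-dimethyl-2,3-dihydro-4H-pyran-4-one ring fused at C7–C8 (ring oxygen on C7, ketone carbon on C8), with 6-OMe, 3-OAc and 1,9-dimethyl | Cc1cc(OC(C)=O)cc2c1C(=O)Oc1c(C)c3c(c(OC)c1O2)OC(C)(C)CC3=O | intermediate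
15 | 6-hydroxy analogue of 14, 3-OAc retained (not isolated) | Cc1cc(OC(C)=O)cc2c1C(=O)Oc1c(C)c3c(c(O)c1O2)OC(C)(C)CC3=O | intermediate
16 | 3,6-dihydroxy analogue of 14 (both phenols free, C4 unsubstituted) | Cc1cc(O)cc2c1C(=O)Oc1c(C)c3c(c(O)c1O2)OC(C)(C)CC3=O | intermediate
17 | CNP0271978.0: 16 with a formyl group at C4, between the 3-hydroxyl and the O5 ether oxygen | Cc1cc(O)c(C=O)c2c1C(=O)Oc1c(C)c3c(c(O)c1O2)OC(C)(C)CC3=O | target

Total step count: 8
Longest linear sequence: 8 steps (1 → 17)

Steps most likely to fail

Step 5 (the unprecedented oxygen insertion). The peracid may fail to add to the strongly conjugated carbonyl, or it may hydroxylate the arenes and over-oxidise the first-formed product. The fallback uses known chemistry only, sets out from 2 and returns at 10, and closes the seven-membered ring by copper-mediated aryl ether formation instead of oxygen insertion. Purchasable 3,4-dimethoxytoluene is formylated (POCl3, DMF) to 4,5-dimethoxy-2-methylbenzaldehyde F1. Dakin-type oxidation (meta-chloroperbenzoic acid, CH2Cl2; then aq. NaOH) gives 4,5-dimethoxy-2-methylphenol F2. NBS (MeCN, 0 °C) brominates the position between the hydroxyl and a methoxy group to give 2-bromo-3,4-dimethoxy-6-methylphenol F3. This phenol is esterified with acid 2 by the mixed-anhydride method ((CF3CO)2O, toluene, rt) to give 2-bromo-3,4-dimethoxy-6-methylphenyl 2,4-diacetoxy-6-methylbenzoate F4. HCl in MeOH removes both acetates and leaves the hindered aryl ester, giving 2-bromo-3,4-dimethoxy-6-methylphenyl 2,4-dihydroxy-6-methylbenzoate F5. Intramolecular Ullmann etherification (CuI, N,N-dimethylglycine, Cs2CO3, dioxane, 100 °C, high dilution) joins the ring-A 2-hydroxyl to the brominated carbon and gives 3-hydroxy-6,7-dimethoxy-1,9-dimethyl-11H-dibenzo[b,e][1,4]dioxepin-11-one F6. Acetylation (Ac2O, pyridine) then gives 10.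

Step 8. Site selectivity may be poor, with the formyl group entering at C2 (ortho to the hydroxyl and para to the ether oxygen) instead of C4. The fallback sets out from 16 and returns at 17 by blocking C2. NBS (MeCN, 0 °C) should brominate the same electronically favoured C2 to give the 2-bromo derivative of 16 F7. Formylation as in step 8 can then only occur at C4 and gives the 2-bromo-4-formyl compound F8. Hydrogenolysis of the aryl bromide (H2, Pd/C, NaOAc, EtOAc, rt, stopped after one equivalent of hydrogen) gives 17.

Step 6. The ring-A acetyl group may migrate or be transferred under AlCl3, the enoyl chloride may polymerise, or ether cleavage and ring closure may stay incomplete (material of the last kind should still converge in step 7). The fallback sets out from 10 and returns at 15; it reverses the order and uses a Brønsted acid on the free catechol. BBr3 (CH2Cl2, −78 → 0 °C, ice–water quench) gives 6,7-dihydroxy-1,9-dimethyl-11-oxo-11H-dibenzo[b,e][1,4]dioxepin-3-yl acetate F9. Condensation of this catechol with 3-methylbut-2-enoic acid in P2O5–MeSO3H at 60 °C (C-acylation at C8 or Fries shift of the 7-O-ester, then oxa-Michael closure) gives 15. Compound 15 is deacetylated with HCl in MeOH, as in the second stage of step 7, to give 16.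

Further compounds
F1 | step 5 | 4,5-dimethoxy-2-methylbenzaldehyde | Cc1cc(OC)c(OC)cc1C=O
F2 | step 5 | 4,5-dimethoxy-2-methylphenol | Cc1cc(OC)c(OC)cc1O
F3 | step 5 | 2-bromo-3,4-dimethoxy-6-methylphenol | Cc1cc(OC)c(OC)c(Br)c1O
F4 | step 5 | 2-bromo-3,4-dimethoxy-6-methylphenyl 2,4-diacetoxy-6-methylbenzoate | Cc1cc(OC(C)=O)cc(OC(C)=O)c1C(=O)Oc1c(C)cc(OC)c(OC)c1Br
F5 | step 5 | 2-bromo-3,4-dimethoxy-6-methylphenyl 2,4-dihydroxy-6-methylbenzoate | Cc1cc(O)cc(O)c1C(=O)Oc1c(C)cc(OC)c(OC)c1Br
F6 | step 5 | 3-hydroxy-6,7-dimethoxy-1,9-dimethyl-11H-dibenzo[b,e][1,4]dioxepin-11-one | Cc1cc(O)cc2c1C(=O)Oc1c(C)cc(OC)c(OC)c1O2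
F7 | step 8 | 2-bromo derivative of 16 | Cc1c(Br)c(O)cc2c1C(=O)Oc1c(C)c3c(c(O)c1O2)OC(C)(C)CC3=O
F8 | step 8 | 2-bromo-4-formyl derivative of 16 (2-bromo 17) | Cc1c(Br)c(O)c(C=O)c2c1C(=O)Oc1c(C)c3c(c(O)c1O2)OC(C)(C)CC3=O
F9 | step 6 | 6,7-dihydroxy-1,9-dimethyl-11-oxo-11H-dibenzo[b,e][1,4]dioxepin-3-yl acetate | Cc1cc(OC(C)=O)cc2c1C(=O)Oc1c(C)cc(O)c(O)c1O2
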